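**Retrosynthetic overview**
- The oxirane is the only ring made (the benzene ring is bought). It is closed last by enantioselective oxygen-atom transfer, forming both C–O bonds, to the 1,1-disubstituted alkene of a fully functionalised 2-arylallyl pentanoate.
- Benzylic CH2OH ⇐ aromatic aldehyde; allylic C–O bond of the pentanoate ⇐ carboxylate SN2 on a 2-arylallyl bromide (both in one flask).
- 2-Arylallyl bromide ⇐ ionic allylic bromination of an isopropenylarene.
- Aryl–isopropenyl bond and phenol isobutyrate ⇐ 4-bromo-3-hydroxybenzaldehyde + isopropenylboronate + isobutyric anhydride (one flask).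

Assumption: operations run in one flask without isolation count as one step; the target is the (R)-epoxide (CIP order at the quaternary carbon: ring O > CH2O-pentanoyl > ring CH2 > aryl).

Abbreviations: Me2N-PDP = C2-symmetric 1,1'-bis{[4-(dimethylamino)pyridin-2-yl]methyl}-2,2'-bipyrrolidine; NPha-Tle-OH = 2-(1,3-dioxo-1H-benzo[de]isoquinolin-2(3H)-yl)-3,3-dimethylbutanoic acid (N-1,8-naphthaloyl-tert-leucine).

**Step 1**
Reactants: 1 4-bromo-3-hydroxybenzaldehyde; 2 4,4,5,5-tetramethyl-2-(prop-1-en-2-yl)-1,3,2-dioxaborolane (isopropenylboronic acid pinacol ester); 3 2-methylpropanoic anhydride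
Product: 5 5-formyl-2-(prop-1-en-2-yl)phenyl 2-methylpropanoate, via phenol aldehyde 4 (not isolated)
Conditions: Pd(dppf)Cl2 (2 mol %), K2CO3 (3.5 equiv), 1,4-dioxane/H2O 4:1, 85 °C, 3 h; then 3 (1.5 equiv), 0 °C, 1 h
Reagents that add atoms: none
Why: Suzuki–Miyaura coupling at the C–Br bond para to the formyl group, then Schotten–Baumann O-acylation of the phenoxide already present in the basic medium, which traps the acid-sensitive 2-isopropenylphenol before it is handled; no stereocentre is formed.

**Step 2**
Reactants: 5 5-formyl-2-(prop-1-en-2-yl)phenyl 2-methylpropanoate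
Product: 6 2-(3-bromoprop-1-en-2-yl)-5-formylphenyl 2-methylpropanoate
Conditions: NBS (1.1 equiv), TsOH·H2O (10 mol %), THF, 65 °C, 4 h
Reagents that add atoms: N-bromosuccinimide O=C1CCC(=O)N1Br
Why: Acid-promoted electrophilic allylic bromination: Br+ adds to the terminal carbon and the tertiary benzylic cation loses a methyl proton to give the 2-arylallyl bromide (the ortho substituent twists the ring and disfavours the conjugated vinyl bromide), while the absence of a radical initiator spares the aldehyde C–H.

**Step 3**
Reactants: 6 2-(3-bromoprop-1-en-2-yl)-5-formylphenyl 2-methylpropanoate; 7 sodium pentanoate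
Product: 9 2-[4-(hydroxymethyl)-2-(2-methylpropanoyloxy)phenyl]prop-2-en-1-yl pentanoate, via aldehyde ester 8 (not isolated)
Conditions: 7 (1.2 equiv), Bu4NI (5 mol %), DMF, 25 °C, 3 h; then NaBH4 (0.5 equiv), EtOH, −20 °C, 20 min; aq. NH4Cl
Reagents that add atoms: none
Why: SN2 alkylation of the carboxylate by the primary allylic bromide forms the allylic C–O bond (SN2' would give the same product because the allyl termini are equivalent), then chemoselective borohydride reduction of the aromatic aldehyde at low temperature, which is far faster than attack on the hindered aryl isobutyrate or the alkyl ester.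

**Step 4**
Reactants: 9 2-[4-(hydroxymethyl)-2-(2-methylpropanoyloxy)phenyl]prop-2-en-1-yl pentanoate
Product: 10 [(2R)-2-[4-(hydroxymethyl)-2-(2-methylpropanoyloxy)phenyl]oxiran-2-yl]methyl pentanoate
Conditions: Fe(OTf)2(Me2N-PDP) (2 mol %) of the handedness required for (R)-10, NPha-Tle-OH (4 mol %, matched enantiomer), H2O2 (1.3 equiv, syringe pump), MeCN, −30 °C, 1 h; aq. Na2S2O3/NaHCO3
Reagents that add atoms: hydrogen peroxide OO
Why: Proposed new method: carboxylic-acid-assisted iron/H2O2 asymmetric epoxidation with a chiral bipyrrolidine complex of divalent iron and an N-protected amino acid co-ligand is the closest known reaction type (high ee with α-alkylstyrenes), but it has not been shown on a 2-arylallyl carboxylate carrying an ortho-acyloxy group and a free benzylic alcohol, nor with this tert-leucine co-ligand; the carboxylate bound cis to the iron hydroperoxide assists O–O heterolysis to a pentavalent oxoiron carboxylate, which should transfer oxygen to the 1,1-disubstituted C=C faster than it abstracts the carbinol C–H at −30 °C with limiting H2O2; the pocket formed by the C2-symmetric bipyrrolidine and the naphthalimide wall of the co-ligand is expected to accept the CH2O-acyl arm but not the twisted ortho-substituted aryl group, so with a ligand pair of the appropriate handedness oxygen goes to the Si face of the aryl-bearing carbon (CH2O-acyl > aryl > =CH2) and gives the (R) epoxide; tert-leucine has no tertiary C–H for the oxidant to attack and 4 mol % of acid is too little to open the benzylic epoxide; the facial sense of a given pair cannot be predicted with certainty, so it is to be established on the first run (both mirror-image pairs are made the same way).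

**Compound list**
1 | 4-bromo-3-hydroxybenzaldehyde | O=Cc1ccc(Br)c(O)c1 | starting material
2 | 4,4,5,5-tetramethyl-2-(prop-1-en-2-yl)-1,3,2-dioxaborolane | CC(=C)B1OC(C)(C)C(C)(C)O1 | starting material
3 | 2-methylpropanoic anhydride | CC(C)C(=O)OC(=O)C(C)C | starting material
4 | 3-hydroxy-4-(prop-1-en-2-yl)benzaldehyde (present as its potassium phenoxide) | CC(=C)c1ccc(C=O)cc1O | intermediate
5 | 5-formyl-2-(prop-1-en-2-yl)phenyl 2-methylpropanoate | CC(C)C(=O)Oc1cc(C=O)ccc1C(C)=C | intermediate
6 | 2-(3-bromoprop-1-en-2-yl)-5-formylphenyl 2-methylpropanoate | CC(C)C(=O)Oc1cc(C=O)ccc1C(=C)CBr | intermediate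
7 | sodium pentanoate | CCCCC(=O)[O-].[Na+] | starting material
8 | 2-[4-formyl-2-(2-methylpropanoyloxy)phenyl]prop-2-en-1-yl pentanoate | CCCCC(=O)OCC(=C)c1ccc(C=O)cc1OC(=O)C(C)C | intermediate
9 | 2-[4-(hydroxymethyl)-2-(2-methylpropanoyloxy)phenyl]prop-2-en-1-yl pentanoate | CCCCC(=O)OCC(=C)c1ccc(CO)cc1OC(=O)C(C)C | intermediate
10 | [(2R)-2-[4-(hydroxymethyl)-2-(2-methylpropanoyloxy)phenyl]oxiran-2-yl]methyl pentanoate | CCCCC(=O)OC[C@@]1(c2ccc(CO)cc2OC(=O)C(C)C)CO1 | target

**Step count and risks**
Total step count: 4 (steps 1 and 3 are each two operations in one flask). Longest linear sequence: 4 (1 → 5 → 6 → 9 → 10).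

Ranked by risk, the steps most likely to fail are step 4 (new), step 2 and step 1; the fallbacks are given in route order.

The coupling/acylation of step 1 can fail because the free ortho-bromophenoxide couples sluggishly, because phenol 4 dimerises, or because the hindered phenoxide is acylated incompletely in water. The fallback sets out from 1 and comes back at 5. The order is inverted and a base-free coupling is used: 1 is acylated first (isobutyryl chloride, Et3N, CH2Cl2, 0 °C) to 2-bromo-5-formylphenyl 2-methylpropanoate F1. F1 is then coupled under neutral Stille conditions with tributyl(prop-1-en-2-yl)stannane (Pd(PPh3)4, toluene, 100 °C), which leaves the aryl ester untouched and never exposes a free isopropenylphenol, to give 5.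

The bromination of step 2 can give the conjugated vinyl bromide, be diverted by capture of the benzylic cation by the neighbouring isobutyrate carbonyl, or damage the aldehyde. The fallback sets out from 5 and comes back at 8. The allylic C–O bond is made by C–H hydroxylation instead of halogenation and substitution: SeO2 (0.5 equiv) with anhydrous t-BuOOH in CH2Cl2 at 25 °C (ene reaction, then 2,3-sigmatropic shift) gives the allylic alcohol 5-formyl-2-(3-hydroxyprop-1-en-2-yl)phenyl 2-methylpropanoate F2. F2 is esterified with pentanoic anhydride (pyridine, DMAP cat., CH2Cl2, 0 °C) to aldehyde ester 8, which is reduced as in the second operation of step 3.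

The new epoxidation of step 4 can fail through low ee, oxidation of the benzylic alcohol to the aldehyde (reducible back with NaBH4 if it is the only defect), or acid opening of the epoxide. The fallback uses only known chemistry, sets out from 5 and ends at 10; it is a hydroxyl-directed Katsuki–Sharpless epoxidation, established for 2-substituted allylic alcohols.
- 5 is taken to allylic alcohol F2 as above.
- F2 is epoxidised with Ti(OiPr)4 (10 mol %), natural L-(+)-diisopropyl tartrate (12 mol %), t-BuOOH and 4 Å sieves in CH2Cl2 at −20 °C. This tartrate antipode delivers oxygen to the same Si face (the sense that gives (S)-glycidol from allyl alcohol) and gives 5-formyl-2-[(2S)-2-(hydroxymethyl)oxiran-2-yl]phenyl 2-methylpropanoate F3. The descriptor is S only because CH2OH ranks below the ring CH2.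
- Prompt acylation with pentanoyl chloride/pyridine at −20 °C, before the isobutyryl group can migrate, gives [(2R)-2-[4-formyl-2-(2-methylpropanoyloxy)phenyl]oxiran-2-yl]methyl pentanoate F4.
- NaBH4 in THF/EtOH at −40 °C reduces the aldehyde without touching the epoxide or the esters and gives 10.

This material also serves as the reference for assigning the absolute configuration of the product of step 4.

**Further compounds**
F1 | step 1 | 2-bromo-5-formylphenyl 2-methylpropanoate | CC(C)C(=O)Oc1cc(C=O)ccc1Br
F2 | step 2 | 5-formyl-2-(3-hydroxyprop-1-en-2-yl)phenyl 2-methylpropanoate | CC(C)C(=O)Oc1cc(C=O)ccc1C(=C)CO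
F3 | step 4 | 5-formyl-2-[(2S)-2-(hydroxymethyl)oxiran-2-yl]phenyl 2-methylpropanoate | OC[C@@]1(c2ccc(C=O)cc2OC(=O)C(C)C)CO1
F4 | step 4 | [(2R)-2-[4-formyl-2-(2-methylpropanoyloxy)phenyl]oxiran-2-yl]methyl pentanoate | CCCCC(=O)OC[C@@]1(c2ccc(C=O)cc2OC(=O)C(C)C)CO1
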